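**Plan**
1. The last C–C cut is C9–C10, made together with the C10–O–angeloyl bond and the C8–H bond: a three-component aldol–Tishchenko union of methyl enone 22, aldehyde 25 and angelaldehyde 27. The feature that allows it is the side-chain anti-1,3-diol C8/C10: C8 carries the free hydroxyl next to C7(=C14H2) and can be a ketone whose only enolisable position is C9, and the only ester of the pair sits on O10.
2. The ring esters are cut next. The C4 isobutyrate and C6 acetate sit on the two axial oxygens of the cis-diol pairs C3/C4 and C5/C6, so they go back to a cyclic orthoester and an acetoxonium ion; the C5 angelate goes back to a Yamaguchi esterification.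
3. C7–C8 is cut to a Shapiro vinyllithium and a Weinreb amide; the C7 acetyl group comes from the isopropenyl group of (R)-carvone, which supplies the six ring carbons, the C4 methyl and C1.
4. Forward order: carvone, C3–OH, C4/C5 epoxide, C5=C6 allylic diol, acetonide, methyl enone, C5/C6 cis-oxygenation, esters, three-component coupling, desilylation. No ring is formed; the carvone ring is kept throughout.
5. Stereochemistry: C1 is bought. C3, C4, C5 and C6 follow by substrate control, each relayed from its neighbour. C10 is set by a chiral zinc catalyst and C8 is relayed from C10 in the same operation.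

Key step: step 17

Remark (notation and one assumption): ring atoms are C1 (side chain), C2 (CH2), C3 (OH), C4 (CH3, O-isobutyryl), C5 (O-angeloyl), C6 (OAc); the side chain is C7(=C14H2)–C8–C9–C10–C11; β is the ring face that carries the C1 substituent, and in the target all four ring oxygens are β (O3 and O5 equatorial, O4 and O6 axial). (Z)-2-Methylbut-2-enal is assumed not to be a dependable catalogue item and is made fresh from angelic acid.

Step 1
Reactants: 1 (R)-(−)-carvone
Product: 2 (1R,5R)-cis-carveol
Conditions: NaBH4, CeCl3·7H2O, MeOH, 0 °C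
Reagents that add atoms: none
Why: Luche 1,2-reduction of the enone, in which hydride adds axially to the half-chair with the isopropenyl group equatorial, so the new C3 hydroxyl is equatorial and cis (β) to the C1 substituent.

Step 2
Reactants: 2 (1R,5R)-cis-carveol
Product: 3 4β,5β-epoxy-3β-alcohol
Conditions: VO(acac)2 (cat.), t-BuOOH, CH2Cl2, 0 °C → rt
Reagents that add atoms: tert-butyl hydroperoxide, CC(C)(C)OO
Why: Vanadium-catalysed hydroxyl-directed epoxidation delivers oxygen to the ring alkene on the face of the C3 hydroxyl, which sets C4 and C5 (both C–O β) and leaves the non-allylic isopropenyl alkene untouched.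

Step 3
Reactants: 3 4β,5β-epoxy-3β-alcohol
Product: 6 4α-methyl-1β-isopropenylcyclohex-5-ene-3β,4β-diol, via hydroxy selenide 4 (not isolated), via selenoxide 5 (not isolated)
Conditions: (PhSe)2, NaBH4, EtOH, reflux; then 30% H2O2, THF, 0 °C → rt
Reagents that add atoms: none
Why: Epoxide-to-allylic-alcohol transposition by selenide opening and selenoxide syn-elimination, in which PhSe− opens the epoxide trans-diaxially at the secondary C5 without touching the C4–O bond (C4 stays β) and the selenoxide can eliminate only toward C6 because C4 has no hydrogen.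

Step 4
Reactants: 6 cyclohex-5-ene-3β,4β-diol
Product: 7 3,4-O-isopropylidene acetal of 6
Conditions: 2,2-dimethoxypropane, PPTS (cat.), CH2Cl2, rt
Reagents that add atoms: 2,2-dimethoxypropane, COC(C)(C)OC
Why: Acid-catalysed transacetalisation of the cis-3,4-diol gives the cis-fused dioxolane, which masks both hydroxyls for the organolithium step and shields the β-face of the ring alkene.

Step 5
Reactants: 7 acetonide
Product: 9 C1-acetyl compound (C7 methyl ketone), via diol 8 (not isolated)
Conditions: K2OsO4·2H2O (2 mol%), NaIO4, 2,6-lutidine, dioxane–H2O (3:1), 0 °C → rt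
Reagents that add atoms: osmium tetroxide (formed from K2OsO4 and turned over by NaIO4), O=[Os](=O)(=O)=O; sodium periodate, [Na+].[O-][I](=O)(=O)=O
Why: Lemieux–Johnson oxidation, in which osmylation is expected at the unhindered 1,1-disubstituted exocyclic alkene rather than at the ring alkene (cis-disubstituted, flanked by the quaternary C4 and deactivated by the allylic C4–O bond), and periodate cleaves the diol to the ketone without touching C1.

Step 6
Reactants: 9 C7 methyl ketone
Product: 10 (E)-2,4,6-triisopropylbenzenesulfonylhydrazone of 9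
Conditions: 2,4,6-triisopropylbenzenesulfonohydrazide, THF, rt
Reagents that add atoms: 2,4,6-triisopropylbenzenesulfonohydrazide, NNS(=O)(=O)c1c(C(C)C)cc(C(C)C)cc1C(C)C
Why: Acid-free condensation of the methyl ketone with the arenesulfonyl hydrazide gives the (E)-hydrazone needed for the Shapiro reaction and keeps the acetonide and the β,γ-unsaturated ketone intact.

Step 7
Reactants: 10 trisylhydrazone
Product: 12 methyl enone C7(=C14H2)–C8(=O)–C9H3, via vinyllithium 11 (not isolated)
Conditions: n-BuLi (2.2 equiv), TMEDA, THF, −78 → 0 °C; then MeC(O)N(OMe)Me, −78 → 0 °C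
Reagents that add atoms: N-methoxy-N-methylacetamide, CC(=O)N(C)OC
Why: Shapiro reaction, in which the hydrazone dianion forms at the methyl group (less substituted α-carbon, syn to the sulfonamide nitrogen), loses sulfinate and N2 to give the 1-substituted vinyllithium, and acylation by the Weinreb amide stops at the ketone, so C1 is not touched.

Step 8
Reactants: 12 methyl enone
Product: 15 5β-hydroxy-6β-acetate, via iodo acetate 13 (not isolated), via acetoxonium ion 14 (not isolated)
Conditions: I2, AgOAc, AcOH, rt, dark; then AcOH–H2O (95:5), 45 °C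
Reagents that add atoms: silver acetate, CC(=O)[O-].[Ag+]; water, O
Why: Woodward cis-hydroxylation, in which acetyl hypoiodite adds to the only nucleophilic alkene (the enone alkene is electron-poor) with iodine on the open α-face and acetate trans-diaxially at C6 on the β-face, silver-assisted displacement of the C5 iodide by the neighbouring acetate (inversion) gives the β-fused acetoxonium ion, and water opens it through the hemiorthoester to the axial C6 acetate and the equatorial C5 hydroxyl, so both new C–O bonds are β.

Step 9
Reactants: 15 5β-hydroxy-6β-acetate; 16 angelic acid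
Product: 18 5β-angelate 6β-acetate 3,4-acetonide, via mixed anhydride 17 (not isolated)
Conditions: 16, 2,4,6-trichlorobenzoyl chloride, Et3N, toluene, rt; then 15, 80 °C
Reagents that add atoms: none
Why: Yamaguchi esterification through the mixed anhydride without DMAP, conditions under which the Z (angelate) geometry is expected to be kept, acylates the only free hydroxyl (C5).

Step 10
Reactants: 18 5β-angelate 6β-acetate 3,4-acetonide
Product: 19 3β,4β-diol
Conditions: TFA–H2O (9:1), CH2Cl2, 0 °C
Reagents that add atoms: none
Why: Mild aqueous acid hydrolyses the dioxolane to the cis-3,4-diol, while the acetate, the angelate and the enone are expected to be stable to these conditions.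

Step 11
Reactants: 19 3β,4β-diol
Product: 21 4β-isobutyrate 3β-alcohol, via cyclic orthoester 20 (not isolated)
Conditions: i-PrC(OMe)3, PPTS (cat.), CH2Cl2, rt; then 80% aq. AcOH, rt
Reagents that add atoms: 1,1,1-trimethoxy-2-methylpropane (trimethyl orthoisobutyrate), COC(OC)(OC)C(C)C; water, O
Why: Orthoester method for regioselective monoacylation of a cis-diol, in which acid-catalysed exchange gives the cyclic 3,4-orthoisobutyrate and kinetic hydrolysis through the hemiorthoester cleaves the bond to the equatorial secondary oxygen, leaving the isobutyrate on the axial tertiary O4 and freeing the C3 hydroxyl.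

Step 12
Reactants: 21 4β-isobutyrate 3β-alcohol
Product: 22 3β-triethylsilyl ether (ketone fragment)
Conditions: TESOTf, 2,6-lutidine, CH2Cl2, −78 °C
Reagents that add atoms: triethylsilyl trifluoromethanesulfonate, CC[Si](CC)(CC)OS(=O)(=O)C(F)(F)F
Why: Silylation of the equatorial secondary C3 hydroxyl with the silyl triflate and a hindered base at low temperature is fast and avoids the alkoxide that would trigger acyl migration from O4 to O3.

Step 13
Reactants: 23 methyl 2-hydroxy-2-methylpropanoate
Product: 24 methyl 2-methyl-2-(triethylsilyloxy)propanoate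
Conditions: TESCl, imidazole, DMF, rt
Reagents that add atoms: chlorotriethylsilane, CC[Si](Cl)(CC)CC
Why: Standard silylation of the tertiary hydroxyl masks the future C11 hydroxyl with the same group as on O3, so that both are removed together at the end.

Step 14
Reactants: 24 methyl 2-methyl-2-(triethylsilyloxy)propanoate
Product: 25 2-methyl-2-(triethylsilyloxy)propanal
Conditions: DIBAL-H, CH2Cl2, −78 °C; Rochelle salt
Reagents that add atoms: none
Why: Partial reduction of the ester with DIBAL-H at low temperature stops at the aluminium hemiacetal, which gives the non-enolisable α-quaternary aldehyde on work-up.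

Step 15
Reactants: 16 angelic acid
Product: 26 (Z)-2-methylbut-2-en-1-ol
Conditions: LiAlH4, Et2O, 0 °C
Reagents that add atoms: none
Why: Hydride reduction of the acid to the allylic alcohol proceeds by 1,2-addition and leaves the trisubstituted Z alkene untouched.

Step 16
Reactants: 26 (Z)-2-methylbut-2-en-1-ol
Product: 27 (Z)-2-methylbut-2-enal (angelaldehyde)
Conditions: Dess–Martin periodinane, NaHCO3, CH2Cl2, 0 °C; used at once as a solution
Reagents that add atoms: none
Why: Buffered Dess–Martin oxidation gives the enal under neutral conditions at low temperature, which avoids Z to E isomerisation.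

Step 17
Reactants: 22 ketone fragment; 25 2-methyl-2-(triethylsilyloxy)propanal; 27 angelaldehyde
Product: 30 (8R,10R)-anti-diol 10-monoangelate bis(triethylsilyl) ether, via aldol 28 (not isolated), via hemiacetal 29 (not isolated)
Conditions: (S,S)-ProPhenol (20 mol%), Et2Zn (40 mol%), 4 Å MS, 25 (1.5 equiv), THF, 0 °C → rt; then 27 (8 equiv), SmI2 (30 mol%), THF, −10 °C, dark
Reagents that add atoms: none
Why: Proposed new method: the dinuclear zinc–ProPhenol catalyst soft-enolises 22 at the C9 methyl group, the only acidic position of the C7(=C14H2)–C8(=O)–C9H3 enone (C7 has no hydrogen and the ester α-positions are far less acidic), and the chiral zinc enolate adds to the non-enolisable aldehyde 25 to form the C9–C10 bond of aldol 28; Sm(III), formed from SmI2 and the enal, then binds the C10 hydroxyl and the C8 carbonyl, the C10 oxygen adds to angelaldehyde 27, and hemiacetal 29 passes its carbinol hydrogen as hydride to C8 through a chair-like six-membered transition state, so that the enal ends as the C10 angelate and the ketone as the free C8 carbinol. The closest known reaction types are the zinc–ProPhenol direct asymmetric aldol addition of methyl vinyl ketones to α-branched aldehydes and the samarium-catalysed Evans–Tishchenko reduction of β-hydroxy ketones (and the aldol–Tishchenko reaction of one ketone with two molecules of one aldehyde); new is the crossed one-flask version with two different aldehydes and a (Z)-enal as the hydride donor. No ring is closed. C10 is set by the catalyst (addition to the Re face of 25, expected for the (S,S)-ligand by analogy with other α-branched aldehydes, gives 10R), and C8 is relayed from C10 by the samarium chelate in which the C10 substituent is equatorial, which gives the 1,3-anti (8R,10R) diol. The step needs the two aldehydes to keep their roles, the Z geometry to survive and the ester to stay on O10: 25 is consumed in the aldol stage before 27 is added and its neopentyl-type hemiacetal is a poor hydride donor, 27 is used in excess at −10 °C where zinc-aldol addition to it is slow, its C=C bond takes no part in the hydride shift, and samarium alkoxides at this temperature are not expected to promote 1,3-acyl migration or retro-aldol cleavage.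

Step 18
Reactants: 30 anti-diol 10-monoangelate bis(triethylsilyl) ether
Product: 31 CNP0332728.1 (target)
Conditions: HF·pyridine, pyridine, THF, 0 °C → rt
Reagents that add atoms: none
Why: Fluoride cleavage of the two triethylsilyl ethers under buffered acidic conditions frees the C3 and C11 hydroxyls without the basic conditions that would promote acyl migration or ester cleavage.

**Compound list**
1 | (R)-(−)-carvone | C=C(C)[C@H]1CC(=O)C(C)=CC1 | starting material
2 | (1R,5R)-cis-carveol (C3–OH cis to the isopropenyl group) | C=C(C)[C@H]1C[C@@H](O)C(C)=CC1 | intermediate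
3 | 4β,5β-epoxy-3β-alcohol (epoxide, hydroxyl and isopropenyl all cis) | C=C(C)[C@H]1C[C@@H](O)[C@@]2(C)O[C@H]2C1 | intermediate
4 | 5α-(phenylselanyl)-3β,4β-diol | C=C(C)[C@H]1C[C@@H](O)[C@@](C)(O)[C@H]([Se]c2ccccc2)C1 | intermediate
5 | selenoxide of 4 | C=C(C)[C@H]1C[C@@H](O)[C@@](C)(O)[C@H]([Se](=O)c2ccccc2)C1 | intermediate
6 | 4α-methyl-1β-isopropenylcyclohex-5-ene-3β,4β-diol | C=C(C)[C@H]1C[C@@H](O)[C@@](C)(O)C=C1 | intermediate
7 | 3,4-O-isopropylidene acetal of 6 | C=C(C)[C@H]1C[C@H]2OC(C)(C)O[C@@]2(C)C=C1 | intermediate
8 | 7,14-diol of 7 (both C7 epimers) | CC(O)(CO)[C@H]1C[C@H]2OC(C)(C)O[C@@]2(C)C=C1 | intermediate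
9 | C1β-acetyl compound (C7 methyl ketone), 3,4-acetonide | CC(=O)[C@H]1C[C@H]2OC(C)(C)O[C@@]2(C)C=C1 | intermediate
10 | (E)-2,4,6-triisopropylbenzenesulfonylhydrazone of 9 | C/C(=N\NS(=O)(=O)c1c(C(C)C)cc(C(C)C)cc1C(C)C)[C@H]1C[C@H]2OC(C)(C)O[C@@]2(C)C=C1 | intermediate
11 | C7 vinyllithium | [Li]C(=C)[C@H]1C[C@H]2OC(C)(C)O[C@@]2(C)C=C1 | intermediate
12 | methyl enone (3-substituted but-3-en-2-one), 3,4-acetonide, C5=C6 alkene | CC(=O)C(=C)[C@H]1C[C@H]2OC(C)(C)O[C@@]2(C)C=C1 | intermediate
13 | 5α-iodo-6β-acetate | CC(=O)C(=C)[C@H]1C[C@H]2OC(C)(C)O[C@@]2(C)[C@H](I)[C@H]1OC(C)=O | intermediate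
14 | 5β,6β-fused 2-methyl-1,3-dioxolan-2-ylium (acetoxonium) acetate | CC(=O)C(=C)[C@H]1C[C@H]2OC(C)(C)O[C@@]2(C)[C@H]2O[C+](C)O[C@@H]12.CC(=O)[O-] | intermediate
15 | 5β-hydroxy-6β-acetate, 3,4-acetonide | CC(=O)C(=C)[C@H]1C[C@H]2OC(C)(C)O[C@@]2(C)[C@@H](O)[C@H]1OC(C)=O | intermediate
16 | angelic acid ((Z)-2-methylbut-2-enoic acid) | C/C=C(/C)C(=O)O | starting material
17 | angelic 2,4,6-trichlorobenzoic anhydride | C/C=C(/C)C(=O)OC(=O)c1c(Cl)cc(Cl)cc1Cl | intermediate
18 | 5β-angelate 6β-acetate, 3,4-acetonide | CC(=O)C(=C)[C@H]1C[C@H]2OC(C)(C)O[C@@]2(C)[C@@H](OC(=O)/C(C)=C\C)[C@H]1OC(C)=O | intermediate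
19 | 3β,4β-diol 5β-angelate 6β-acetate | CC(=O)C(=C)[C@H]1C[C@@H](O)[C@@](C)(O)[C@@H](OC(=O)/C(C)=C\C)[C@H]1OC(C)=O | intermediate
20 | cyclic 3,4-(methyl orthoisobutyrate) (both epimers at the orthoester carbon) | CC(=O)C(=C)[C@H]1C[C@H]2OC(OC)(C(C)C)O[C@@]2(C)[C@@H](OC(=O)/C(C)=C\C)[C@H]1OC(C)=O | intermediate
21 | 4β-isobutyrate 3β-alcohol 5β-angelate 6β-acetate | CC(=O)C(=C)[C@H]1C[C@@H](O)[C@@](C)(OC(=O)C(C)C)[C@@H](OC(=O)/C(C)=C\C)[C@H]1OC(C)=O | intermediate
22 | 3β-triethylsilyl ether of 21 (ketone fragment) | CC(=O)C(=C)[C@H]1C[C@@H](O[Si](CC)(CC)CC)[C@@](C)(OC(=O)C(C)C)[C@@H](OC(=O)/C(C)=C\C)[C@H]1OC(C)=O | intermediate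
23 | methyl 2-hydroxy-2-methylpropanoate | COC(=O)C(C)(C)O | starting material
24 | methyl 2-methyl-2-(triethylsilyloxy)propanoate | COC(=O)C(C)(C)O[Si](CC)(CC)CC | intermediate
25 | 2-methyl-2-(triethylsilyloxy)propanal | O=CC(C)(C)O[Si](CC)(CC)CC | intermediate
26 | (Z)-2-methylbut-2-en-1-ol | C/C=C(/C)CO | intermediate
27 | (Z)-2-methylbut-2-enal (angelaldehyde) | C/C=C(/C)C=O | intermediate
28 | (10R)-aldol (β-hydroxy enone: C8 ketone, C10–OH, C11–OTES) | C=C(C(=O)C[C@@H](O)C(C)(C)O[Si](CC)(CC)CC)[C@H]1C[C@@H](O[Si](CC)(CC)CC)[C@@](C)(OC(=O)C(C)C)[C@@H](OC(=O)/C(C)=C\C)[C@H]1OC(C)=O | intermediate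
29 | O10 hemiacetal of 28 with 27 (samarium-bound; hemiacetal carbon unassigned) | C=C(C(=O)C[C@@H](OC(O)/C(C)=C\C)C(C)(C)O[Si](CC)(CC)CC)[C@H]1C[C@@H](O[Si](CC)(CC)CC)[C@@](C)(OC(=O)C(C)C)[C@@H](OC(=O)/C(C)=C\C)[C@H]1OC(C)=O | intermediate
30 | (8R,10R)-anti-diol 10-monoangelate, 3,11-bis(triethylsilyl) ether | C=C([C@H](O)C[C@@H](OC(=O)/C(C)=C\C)C(C)(C)O[Si](CC)(CC)CC)[C@H]1C[C@@H](O[Si](CC)(CC)CC)[C@@](C)(OC(=O)C(C)C)[C@@H](OC(=O)/C(C)=C\C)[C@H]1OC(C)=O | intermediate
31 | CNP0332728.1 | C=C([C@H](O)C[C@@H](OC(=O)/C(C)=C\C)C(C)(C)O)[C@H]1C[C@@H](O)[C@@](C)(OC(=O)C(C)C)[C@@H](OC(=O)/C(C)=C\C)[C@H]1OC(C)=O | target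

**Count**
Total steps: 18. Longest linear sequence: 14 steps (steps 1–12, 17, 18); steps 13–14 and 15–16 make the two aldehydes.

**Steps most likely to fail, with fallbacks**

Step 17 (proposed new method). The zinc catalyst may turn over poorly when the ketone is the limiting partner, the remote ring stereocentres may erode the facial selectivity at C10, and the aldol may cyclise onto the enone. In the second stage, residual 25 may compete as hydride donor, or the enal may isomerise before hydride transfer. The fallback uses two known reactions in separate flasks and sets out from 22. Enolisation with (−)-Ipc2BCl (the antipode expected to give Re-face addition for a methyl ketone) and Et3N in Et2O gives the enol diisopinocampheylborinate F1. Addition of 25 at −78 °C gives the boron aldolate F2 under reagent control, and oxidative work-up (H2O2, pH 7 buffer, MeOH) releases aldol 28, which is isolated and purified. 28 is then submitted to the samarium-catalysed Evans–Tishchenko reduction with 27 (SmI2, THF, −10 °C) and returns to the route at 30.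

Step 8. Iodine and acetate may add from the wrong faces, the acetonide may be lost in wet acetic acid, and the acetyl group may equilibrate between O5 and O6. The fallback sets out from 12 and replaces the iodonium pathway by an epoxide pathway. Epoxidation with mCPBA (NaHCO3, CH2Cl2) on the face anti to the dioxolane gives the 5α,6α-epoxide F3. Opening with acetate (Bu4NOAc, AcOH, toluene, 60 °C) gives the trans hydroxy acetate F4, drawn as the trans-diaxial 6β-acetate 5α-alcohol. Triflation of the free hydroxyl (Tf2O, pyridine, CH2Cl2, −20 °C) gives the triflate F5. It ionises with participation of the neighbouring acetate to the acetoxonium ion 14, and added water returns to the route at 15. Either regiochemistry of epoxide opening should converge on 14, because both trans hydroxy acetates lead to the same β-fused ion.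

Step 11. The hemiorthoester may collapse in the other direction and place the ester on O3, or the isobutyryl group may migrate from O4 to O3 under the acidic conditions. The fallback sets out from 19 and acylates the tertiary alcohol directly. Selective silylation of the secondary C3 hydroxyl (TESCl, imidazole, DMF, 0 °C) gives the 3β-triethylsilyl ether 4β-alcohol F6. Acylation of the tertiary hydroxyl with isobutyric anhydride promoted by MgBr2·OEt2 and Et3N (CH2Cl2, rt) returns to the route at 22.

**Further compounds**
F1 | step 17 | enol diisopinocampheylborinate of 22 | C=C(OB([C@@H]1C[C@@H]2C[C@H]([C@H]1C)C2(C)C)[C@@H]1C[C@@H]2C[C@H]([C@H]1C)C2(C)C)C(=C)[C@H]1C[C@@H](O[Si](CC)(CC)CC)[C@@](C)(OC(=O)C(C)C)[C@@H](OC(=O)/C(C)=C\C)[C@H]1OC(C)=O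
F2 | step 17 | O10 diisopinocampheylboron aldolate of 28 | C=C(C(=O)C[C@@H](OB([C@@H]1C[C@@H]2C[C@H]([C@H]1C)C2(C)C)[C@@H]1C[C@@H]2C[C@H]([C@H]1C)C2(C)C)C(C)(C)O[Si](CC)(CC)CC)[C@H]1C[C@@H](O[Si](CC)(CC)CC)[C@@](C)(OC(=O)C(C)C)[C@@H](OC(=O)/C(C)=C\C)[C@H]1OC(C)=O
F3 | step 8 | 5α,6α-epoxide of 12 | CC(=O)C(=C)[C@H]1C[C@H]2OC(C)(C)O[C@@]2(C)[C@@H]2O[C@H]12
F4 | step 8 | 6β-acetate 5α-alcohol (trans hydroxy acetate) | CC(=O)C(=C)[C@H]1C[C@H]2OC(C)(C)O[C@@]2(C)[C@H](O)[C@H]1OC(C)=O
F5 | step 8 | 6β-acetate 5α-triflate | CC(=O)C(=C)[C@H]1C[C@H]2OC(C)(C)O[C@@]2(C)[C@H](OS(=O)(=O)C(F)(F)F)[C@H]1OC(C)=O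
F6 | step 11 | 3β-triethylsilyl ether 4β-alcohol 5β-angelate 6β-acetate | CC(=O)C(=C)[C@H]1C[C@@H](O[Si](CC)(CC)CC)[C@@](C)(O)[C@@H](OC(=O)/C(C)=C\C)[C@H]1OC(C)=O
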